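## Analysis of the target

The target 24 is a depsidone. Two benzene rings, ring A and ring B, are joined by a diaryl ether oxygen and by an aryl ester, which together close a central seven-membered lactone. Ring B also carries a fused five-membered hydroxy lactone (a 3-hydroxyphthalide).

The ring carbons are labelled by what they carry. Ring A: a1 (OCH3), a2 (H), a3 (CH3), a4 (the ester carbonyl), a5 (the ether oxygen), a6 (OH). Ring B: b1 (the ether oxygen), b2 (the ester oxygen), b3 (CH3), b4 (OH), b5 (the lactone carbonyl), b6 (the lactol carbon).

The only stereocentre is the lactol carbon on b6, with (R) configuration. It is a cyclic acyl hemiacetal that can open to the 2-formylbenzoic acid tautomer. It has no neighbouring stereocentre to relay from, so it must be set last and under neutral conditions.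

The sensitive groups are the aryl ester of the seven-membered ring (hydroxide, hydroperoxide), the lactol (base), the free phenols, and the one C–H position of the electron-rich ring A (a2), which is open to electrophiles.

The difficulty lies in ring B, which is hexasubstituted with six different groups, and in the ether oxygen, which is flanked by four ortho substituents (a4, a6, b2, b6). A late C–O coupling of two finished rings is therefore the least promising bond formation.

The strategy rests on one feature. Carbons b6 and b5 are already linked through three atoms (lactol carbon, ring oxygen, carbonyl carbon), and b1 carries the oxygen to ring A. Ring B can therefore be cut into three two-carbon units, b1–b6, b5–b4 and b2–b3. The first two are tied together by the lactone atoms, and the first is bound to ring A as an aryl alkynyl ether.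

## Retrosynthetic reasoning

**Stereocentre (24 to 23 to 22).** The (R)-lactol 24 is traced to its acetate 23 and this to the racemic lactol 22. Only the acetyl C–O bond is cut; the bond at the stereocentre is never broken. Because 22 epimerises by ring opening, a lipase that acetylates one enantiomer can convert all of it into 23, which no longer epimerises. The forward reactions must transfer and then remove the acyl group without ionising the acetal carbon.

**Oxygen at b4 and the protecting groups (22 to 21 to 19).** The lactol and the a6 phenol of 22 are masked in 21 as a methyl acetal and a methoxymethyl ether, both removed by one aqueous acid treatment. The b4–O bond is traced to a C–I bond in 19 and further to a C–Si bond in 16. Silicon is chosen because an alkyne can carry it through a cycloaddition, and because ring B has no C–H bond, so an ipso substitution is the only way to reach b4.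

**Seven-membered lactone (19 to 18 to 17 to 16).** The ester bond between the a4 carbonyl and the b2 oxygen is cut, not the ether bond. The ester closes intramolecularly from the seco acid 18, whereas the ether is the hindered bond. In 18 the b2 hydroxyl is the only free hydroxyl, so the closure has no competitor. Both the silyl ether at b2 and the silyl-based ester at a4 in 17 fall to fluoride in one operation, which is why that ester was chosen.

**Key disconnection (16 to 12 and 15).** Three ring B bonds are cut at once: b1–b2, b3–b4 and b5–b6. This leaves the diyne 12, whose two alkynes are tethered by exactly the three lactone atoms, and the siloxyalkyne 15, which brings b2 with its oxygen and b3 with its methyl group. The gain is that ring B and the five-membered lactone appear in one step around an ether bond that already exists. The forward reaction has to favour cross-cycloaddition over self-reaction and fix one orientation of 15.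

**Acyloxy acetal (12 to 9 and 10).** The bond between the ester oxygen and the acetal carbon is cut. The dimethyl acetal 9 offers one methoxyl as a leaving group, and the acid 10 enters as a carboxylate. The acetal carbon is thus kept at the aldehyde oxidation level throughout, and no oxidation of a phthalide is needed later.

**Alkynyl ether (9 to 5 and 7).** The O–C(sp) bond is cut. The phenol oxygen of 5 is joined to the dibromoalkene 7 at an unhindered vinylic carbon, and the alkyne is then formed by elimination. This is the ether bond of the target, made while ring B does not yet exist.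

**Building blocks.** The salicylate 5 is traced through acid 4, aldehyde 3 and catechol 2 to the commercial aldehyde 1. Compound 1 already holds every carbon and oxygen of ring A, and its three methoxyls are told apart by their position relative to the carbonyl group. Compound 7 comes from aldehyde 6, and 15 from the acetylide 13.

## Alternatives that were turned down

**Alternative 1: cyclobutenone ring expansion to ring B.**
- Disconnection: only ring B is built. The bond b4–b5 is cut and the ring is traced to the squarate-derived cyclobutenone A1.
- Forward key step: heating A1 opens the four-membered ring to a dienylketene. Its ketene carbon closes onto the terminal alkene carbon, and tautomerisation gives phenol A2.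
- For it: the thermal ring expansion is dependable for pentasubstituted phenols and needs no metal and no fragile alkynyl ether. The order of additions to the four-membered ring fixes the place of every substituent. On regiochemical certainty it is stronger than a cycloaddition with an unsymmetrical third alkyne.
- Against it: A2 contains no ring of the target other than ring B. Carbon b5 is still C–H and must be carboxylated between an acetal and a phenol. The diaryl ether must then be made by coupling the b1 oxygen, flanked by the acetal carbon and a benzyloxy group, with a ring A halide that is itself flanked on both sides. That is the bond judged hardest, and the seven-membered lactone and the lactol follow only after it.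
- Comparison: the chosen route accepts a regiochemical question in one step and in return needs no hindered C–O coupling, forming two rings and three bonds where this alternative forms one ring.

**Alternative 2: acyloxy shift in a spiro quinol ketal.**
- Disconnection: the ester C–O bond at b2 is traced to a 1,2-shift. In the spiro ketal A3 both oxygens sit on b1, and ring B is a cyclohexa-2,5-dienone.
- Forward key step: acid ionises the acyl C–O bond of the ketal, a carboxylate oxygen bonds to b2 (the CH carbon next to the spiro centre), and loss of the proton aromatises ring B. The six-membered spiro ring becomes the seven-membered lactone of A4.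
- For it: the ether oxygen is attached to b1 while b1 is not an aromatic carbon, so no hindered aryl C–O coupling is needed. The sequence is short and clearly stronger in step economy than the chosen route.
- Against it: ionisation places positive charge on a dienone that carries a formyl group, an ester and a ketone, so it is strongly disfavoured. Hydrolytic return to a quinone and the ring A acid, or migration of the aryloxy oxygen instead of the acyloxy oxygen, would compete. Making A3 requires oxidative dearomatisation of an electron-poor phenol in the presence of an aldehyde. From A4 a methyl ester must still be hydrolysed next to the aryl ester of the seven-membered ring.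
- Comparison: the chosen route is longer, but the lactone is formed directly at the right oxidation level and every ring B substituent is placed by the alkyne that carries it.

**Alternative 3: anodic closure of the ether bond in a depside.**
- Disconnection: the ether bond a5–O is cut. The precursor is the depside A5, with the ester already in place, C–H at a5, a free a6 hydroxyl and a free b1 hydroxyl.
- Forward key step: oxidation at a carbon anode in a fluorinated alcohol, in which the b1 oxygen bonds to a5 and closes the seven-membered ring of A6.
- For it: it is by far the most convergent plan. Two rings are made separately by classical aromatic chemistry and joined by esterification, no prefunctionalisation at a5 is needed, and A6 is one acid treatment away from the racemic lactol. In step count it is clearly stronger than the chosen route.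
- Against it: ring A, with its free hydroxyl and methoxyl, is oxidised first. Its oxidised form is attacked by oxygen nucleophiles mainly para to the hydroxyl (a3, which bears the methyl group) or at the methoxyl-bearing carbon. The nucleophile is a weakly nucleophilic phenol hydrogen-bonded to an ortho formyl group, and anodic phenol couplings that form C–O bonds in a seven-membered ring have little support. A6 is a more electron-rich catechol ether than A5 and would be oxidised further.
- Comparison: the chosen route pays with length, and in return the ether bond is formed where there is no choice of position and no oxidant meets the product.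

Key step: step 9

Assumption (remark on the chemistry): the lactol carbon of 24 epimerises through the ring-opened formyl acid, so 24 is taken as the (R)-lactol as released and isolated cold under neutral, base-free conditions, with limited configurational life in solution.

## Route

Step 1
Reactants: 1 trimethoxy aldehyde (2,3,4-trimethoxy-6-methylbenzaldehyde)
Product: 2 catechol aldehyde (2,3-dihydroxy-4-methoxy-6-methylbenzaldehyde)
Conditions: BCl3 (3 equiv), CH2Cl2, −10 °C to rt; aq. work-up
Reagents that add atoms: none
Why: Chelation-controlled ether cleavage: BCl3 binds the aldehyde oxygen and removes the ortho methoxyl, and the aryloxyboron chloride so formed delivers the second cleavage to the neighbouring methoxyl, while the para methoxyl, which cannot chelate, should stay (Lewis acid demethylation of ortho-alkoxy aryl carbonyl compounds).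

Step 2
Reactants: 2 catechol aldehyde
Product: 3 mono-protected aldehyde (2-hydroxy-4-methoxy-3-(methoxymethoxy)-6-methylbenzaldehyde)
Conditions: NaH (2.2 equiv), DMF, 0 °C; then MOMCl (1.0 equiv), 0 °C
Reagents that add atoms: chloromethyl methyl ether (COCCl)
Why: Williamson alkylation of the dianion: the phenoxide ortho to the aldehyde is delocalised into the carbonyl group and chelated by sodium, so one equivalent of the chloride should react at the other, more basic oxygen (a6), as is known for 2,3-dihydroxybenzaldehydes.

Step 3
Reactants: 3 mono-protected aldehyde
Product: 4 salicylic acid (2-hydroxy-4-methoxy-3-(methoxymethoxy)-6-methylbenzoic acid)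
Conditions: NaClO2, NaH2PO4, 2-methyl-2-butene, t-BuOH–THF–H2O, 0 °C to rt
Reagents that add atoms: NaClO2, sodium chlorite ([Na+].[O-]Cl=O)
Why: Lindgren–Pinnick oxidation, a reaction developed on hydroxybenzaldehydes; the buffer keeps the pH near 4 so that the methoxymethyl ether survives, and the alkene removes HOCl before it can chlorinate the electron-rich ring.

Step 4
Reactants: 4 salicylic acid
Product: 5 ring A salicylate (2-(trimethylsilyl)ethyl 2-hydroxy-4-methoxy-3-(methoxymethoxy)-6-methylbenzoate)
Conditions: Me3SiCH2CH2OH (1.1 equiv), PPh3, DIAD, THF, 0 °C to rt
Reagents that add atoms: 2-(trimethylsilyl)ethanol (C[Si](C)(C)CCO)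
Why: Mitsunobu esterification: the carboxylate, far more acidic than the hydrogen-bonded phenol, displaces the activated primary alcohol at carbon, so the hindrance of the di-ortho-substituted carbonyl group does not matter. This ester is chosen because fluoride later removes it together with the silyl ether on ring B, without acid.

Step 5
Reactants: 6 glyoxal monoacetal (2,2-dimethoxyacetaldehyde)
Product: 7 dibromoalkene (1,1-dibromo-3,3-dimethoxyprop-1-ene)
Conditions: CBr4, PPh3, Et3N, CH2Cl2, 0 °C (6 extracted from its aqueous solution into CH2Cl2 and dried over MgSO4)
Reagents that add atoms: tetrabromomethane (BrC(Br)(Br)Br)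
Why: Ramirez dibromo-olefination (first stage of the Corey–Fuchs sequence); the amine buffers HBr so that the dimethyl acetal is kept.

Step 6
Reactants: 5 ring A salicylate; 7 dibromoalkene
Product: 9 ring A ynol ether acetal (2-(trimethylsilyl)ethyl 2-(3,3-dimethoxyprop-1-ynyloxy)-4-methoxy-3-(methoxymethoxy)-6-methylbenzoate), via bromo enol ether 8 (not isolated)
Conditions: CuI (10 mol%), 2,2'-bipyridine (20 mol%), K3PO4, toluene, 110 °C; then KOtBu, THF, 0 °C to rt
Reagents that add atoms: none
Why: Copper-catalysed vinylic C–O coupling of a phenol with a 1,1-dibromoalkene (Ullmann type, the bromine trans to the substituent reacting), then anti-elimination of HBr from the (Z)-bromo enol ether, the established route to aryl ynol ethers. The ether bond that will later be flanked by four ortho groups is made here at an unhindered vinylic carbon, and the ester is shielded against tert-butoxide by its two ortho groups.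

Step 7
Reactants: 9 ring A ynol ether acetal; 10 silylpropiolic acid (3-(trimethylsilyl)prop-2-ynoic acid)
Product: 12 diyne with acyloxy acetal tether (racemic 1-methoxy-3-(ring A aryloxy)prop-2-ynyl 3-(trimethylsilyl)prop-2-ynoate), via chloro ether 11 (not isolated)
Conditions: AcCl (1.05 equiv), ZnBr2 (1 mol%), 2,6-di-tert-butylpyridine (10 mol%), CH2Cl2, −20 to 0 °C; then 10, i-Pr2NEt, −20 °C to rt; filtration through Et3N-deactivated silica
Reagents that add atoms: none
Why: Exchange of an acetal to an α-chloro ether with an acyl chloride under zinc halide catalysis, then O-alkylation of the carboxylate by the α-chloro ether, the reaction type by which alkoxymethyl esters are made. The propargylic acetal ionises to an oxocarbenium ion conjugated with the aryloxyalkyne and should therefore react before the methoxymethyl ether; the hindered pyridine takes up traces of HCl that would add to the ynol ether.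

Step 8
Reactants: 13 propynyllithium (prop-1-ynyllithium)
Product: 15 siloxyalkyne (triisopropyl(prop-1-ynyloxy)silane), via lithium ynolate 14 (not isolated)
Conditions: t-BuOOH (anhydrous, decane), LiN(SiMe3)2, THF, −78 °C; add 13, −78 to 0 °C; then i-Pr3SiOTf, −78 to 0 °C
Reagents that add atoms: tert-butyl hydroperoxide (CC(C)(C)OO); triisopropylsilyl trifluoromethanesulfonate (CC(C)[Si](OS(=O)(=O)C(F)(F)F)(C(C)C)C(C)C)
Why: Oxidation of a lithium acetylide by lithium tert-butyl peroxide (attack of the acetylide carbon on the O–O bond) gives the lithium ynolate, and the bulky silyl triflate reacts at oxygen, where small silyl groups would give silyl ketenes.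

Step 9
Reactants: 12 diyne with acyloxy acetal tether; 15 siloxyalkyne
Product: 16 cycloadduct (racemic 2-(trimethylsilyl)ethyl 4-methoxy-2-{[3-methoxy-6-methyl-1-oxo-5-(triisopropylsilyloxy)-7-(trimethylsilyl)-1,3-dihydro-2-benzofuran-4-yl]oxy}-3-(methoxymethoxy)-6-methylbenzoate)
Conditions: [Rh(cod)2]BF4 (10 mol%), rac-BINAP (10 mol%), H2 (1 atm) pre-activation then argon; 15 (3 equiv), CH2Cl2, rt, slow addition of 12
Reagents that add atoms: none
Why: Cationic monovalent rhodium, freed of cyclooctadiene by hydrogenation and carrying BINAP, binds both alkynes of 12 and couples them oxidatively to a trivalent rhodacyclopentadiene; 15 then coordinates and inserts into a Rh–C bond, and reductive elimination releases the arene and the catalyst. The closest known reaction type is the cationic rhodium–bisphosphine (2+2+2) cycloaddition of ester-linked 1,6-diynes with monoalkynes to phthalides, which is also known for diynes with aryl alkynyl ether ends and for heteroatom-substituted alkyne partners. The five-membered lactone closes in the oxidative coupling through the bond b5–b6, a closure enforced by the three-atom tether (acetal carbon, oxygen, carbonyl carbon); ring B closes through the bonds b1–b2 and b3–b4 to the third alkyne. No stereocentre is formed and the acetal carbon stays racemic, so racemic ligand suffices. The step needs cross-cycloaddition instead of self-reaction, which the intramolecular pairing of the two alkynes of 12, its slow addition and the excess of 15 should secure, and it needs one orientation of 15. That orientation should follow from polarity and size: the methyl-bearing carbon of 15, its nucleophilic end, bonds to the silyl-bearing carbon of the metallacycle, which is the electrophilic β-carbon of the unsaturated ester, and the reverse orientation would put the triisopropylsiloxy group next to the trimethylsilyl group. Because the Lewis-acidic metal could ionise the propargylic acyloxy acetal, a non-coordinating chlorinated solvent and room temperature are chosen.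

Step 10
Reactants: 16 cycloadduct
Product: 17 aryl iodide (as 16, with iodine in place of the trimethylsilyl group at b4; racemic)
Conditions: ICl (1.05 equiv), CH2Cl2, −78 to −20 °C; aq. Na2S2O3
Reagents that add atoms: iodine monochloride (ClI)
Why: ipso-Iododesilylation (electrophilic aromatic substitution at the silicon-bearing carbon): b4 is para to the aryloxy oxygen, the intermediate cation is stabilised by the β-silicon effect, and ring B has no C–H position; the alkyl–silicon bond of the ester and the silyl ether are inert to ICl. One equivalent at low temperature is used because a2 of ring A is the only competing nucleophilic carbon.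

Step 11
Reactants: 17 aryl iodide
Product: 18 seco acid (racemic 2-[(5-hydroxy-7-iodo-3-methoxy-6-methyl-1-oxo-1,3-dihydro-2-benzofuran-4-yl)oxy]-4-methoxy-3-(methoxymethoxy)-6-methylbenzoic acid)
Conditions: Bu4NF (4 equiv), THF, 0 °C to rt; cold dil. HCl to pH 3
Reagents that add atoms: none
Why: Fluoride cleaves the aryl silyl ether at silicon and fragments the 2-(trimethylsilyl)ethyl ester to carboxylate, ethene and Me3SiF (β-elimination), so the seco acid is set free without acid or hydroxide. The methoxymethyl ether, the methyl acetal and the aryl iodide do not react with fluoride.

Step 12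
Reactants: 18 seco acid
Product: 19 depsidone iodide (seven-membered lactone closed between the a4 carbonyl and the b2 oxygen; a6 methoxymethyl ether, b4 iodine, lactol carbon as methyl acetal; racemic)
Conditions: DCC (1.5 equiv), DMAP (10 mol%), CH2Cl2 (0.005 M), 0 °C to rt
Reagents that add atoms: none
Why: Carbodiimide lactonisation (Steglich type) of a 2-aryloxybenzoic acid onto the ortho hydroxyl of the other ring, the standard depsidone closure. The b2 hydroxyl is the only free hydroxyl in 18 and the diaryl ether holds acid and phenol close together, so the seven-membered ring should form at high dilution.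

Step 13
Reactants: 19 depsidone iodide
Product: 21 depsidone phenol (as 19, with hydroxyl at b4; racemic), via pinacol boronate 20 (not isolated)
Conditions: B2pin2, PdCl2(dppf) (5 mol%), KOAc, 1,4-dioxane, 85 °C; then Me3NO, THF, 60 °C
Reagents that add atoms: trimethylamine N-oxide (C[N+](C)(C)[O-])
Why: Miyaura borylation of the aryl iodide (oxidative addition to zerovalent palladium, transmetalation with the diboron, reductive elimination), then oxidation of the boronate by the amine N-oxide with migration of the aryl group from boron to oxygen. The N-oxide is chosen over alkaline peroxide because the aryl ester of the seven-membered ring would not survive hydroperoxide.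

Step 14
Reactants: 21 depsidone phenol
Product: 22 racemic lactol (racemic form of the target)
Conditions: 3 M aq. HCl–THF (1:2), 55 °C
Reagents that add atoms: water (O)
Why: Acid hydrolysis of two acetals: the methoxymethyl ether gives the a6 phenol, and the 3-methoxyphthalide gives the lactol through the benzylic cation that the ring oxygen stabilises; aryl esters are stable to aqueous acid. The lactol is formed racemic.

Step 15
Reactants: 22 racemic lactol
Product: 23 (R)-lactol acetate (target with the lactol hydroxyl acetylated, (R) at the acetal carbon)
Conditions: immobilised Burkholderia cepacia lipase (or the lipase found by screening to give the (R)-acetate), vinyl acetate, Et3N (10 mol%), MTBE, 4 Å MS, 35 °C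
Reagents that add atoms: vinyl acetate (C=COC(C)=O)
Why: Lipase-catalysed dynamic kinetic resolution by acyl transfer, as known for 5-hydroxyfuranones and related cyclic acyl hemiacetals: the lactol enantiomers interconvert through the ring-opened formyl acid (helped by the amine), the enzyme acetylates one of them irreversibly because the enol leaving group tautomerises, and the acetate no longer epimerises. The (R) configuration is set by the active site of the enzyme, which must be selected for this sense; any phenol acetate formed on the side is removed in step 16.

Step 16
Reactants: 23 (R)-lactol acetate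
Product: 24 target ((R)-lactol)
Conditions: same lipase, n-BuOH (5 equiv), MTBE, 0–5 °C; filtration; crystallisation without base
Reagents that add atoms: none
Why: Lipase-catalysed alcoholysis cleaves the acyl–oxygen bond and not the bond at the stereocentre, so the configuration is retained, and the enzyme that made the (R)-acetate accepts it again, which passes the material through a second enantiodiscrimination. Low temperature and the absence of base keep epimerisation of the free lactol slow during reaction and isolation.

## Compound list

1 | 2,3,4-trimethoxy-6-methylbenzaldehyde | COc1cc(C)c(C=O)c(OC)c1OC | starting material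
2 | 2,3-dihydroxy-4-methoxy-6-methylbenzaldehyde | COc1cc(C)c(C=O)c(O)c1O | intermediate
3 | 2-hydroxy-4-methoxy-3-(methoxymethoxy)-6-methylbenzaldehyde | COCOc1c(OC)cc(C)c(C=O)c1O | intermediate
4 | 2-hydroxy-4-methoxy-3-(methoxymethoxy)-6-methylbenzoic acid | COCOc1c(OC)cc(C)c(C(=O)O)c1O | intermediate
5 | 2-(trimethylsilyl)ethyl 2-hydroxy-4-methoxy-3-(methoxymethoxy)-6-methylbenzoate | COCOc1c(OC)cc(C)c(C(=O)OCC[Si](C)(C)C)c1O | intermediate
6 | 2,2-dimethoxyacetaldehyde | COC(OC)C=O | starting material
7 | 1,1-dibromo-3,3-dimethoxyprop-1-ene | COC(OC)C=C(Br)Br | intermediate
8 | 2-(trimethylsilyl)ethyl 2-{[(Z)-1-bromo-3,3-dimethoxyprop-1-enyl]oxy}-4-methoxy-3-(methoxymethoxy)-6-methylbenzoate | COCOc1c(OC)cc(C)c(C(=O)OCC[Si](C)(C)C)c1O/C(Br)=C/C(OC)OC | intermediate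
9 | 2-(trimethylsilyl)ethyl 2-(3,3-dimethoxyprop-1-ynyloxy)-4-methoxy-3-(methoxymethoxy)-6-methylbenzoate | COCOc1c(OC)cc(C)c(C(=O)OCC[Si](C)(C)C)c1OC#CC(OC)OC | intermediate
10 | 3-(trimethylsilyl)prop-2-ynoic acid | C[Si](C)(C)C#CC(=O)O | starting material
11 | 2-(trimethylsilyl)ethyl 2-(3-chloro-3-methoxyprop-1-ynyloxy)-4-methoxy-3-(methoxymethoxy)-6-methylbenzoate (racemic) | COCOc1c(OC)cc(C)c(C(=O)OCC[Si](C)(C)C)c1OC#CC(Cl)OC | intermediate
12 | 1-methoxy-3-{3-methoxy-2-(methoxymethoxy)-5-methyl-6-[2-(trimethylsilyl)ethoxycarbonyl]phenoxy}prop-2-ynyl 3-(trimethylsilyl)prop-2-ynoate (racemic) | COCOc1c(OC)cc(C)c(C(=O)OCC[Si](C)(C)C)c1OC#CC(OC)OC(=O)C#C[Si](C)(C)C | intermediate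
13 | prop-1-ynyllithium | [Li]C#CC | starting material
14 | lithium prop-1-yn-1-olate | CC#C[O-].[Li+] | intermediate
15 | triisopropyl(prop-1-ynyloxy)silane | CC#CO[Si](C(C)C)(C(C)C)C(C)C | intermediate
16 | 2-(trimethylsilyl)ethyl 4-methoxy-2-{[3-methoxy-6-methyl-1-oxo-5-(triisopropylsilyloxy)-7-(trimethylsilyl)-1,3-dihydro-2-benzofuran-4-yl]oxy}-3-(methoxymethoxy)-6-methylbenzoate (racemic) | COCOc1c(OC)cc(C)c(C(=O)OCC[Si](C)(C)C)c1Oc1c(O[Si](C(C)C)(C(C)C)C(C)C)c(C)c([Si](C)(C)C)c2C(=O)OC(OC)c12 | intermediate
17 | 2-(trimethylsilyl)ethyl 2-{[7-iodo-3-methoxy-6-methyl-1-oxo-5-(triisopropylsilyloxy)-1,3-dihydro-2-benzofuran-4-yl]oxy}-4-methoxy-3-(methoxymethoxy)-6-methylbenzoate (racemic) | COCOc1c(OC)cc(C)c(C(=O)OCC[Si](C)(C)C)c1Oc1c(O[Si](C(C)C)(C(C)C)C(C)C)c(C)c(I)c2C(=O)OC(OC)c12 | intermediate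
18 | 2-[(5-hydroxy-7-iodo-3-methoxy-6-methyl-1-oxo-1,3-dihydro-2-benzofuran-4-yl)oxy]-4-methoxy-3-(methoxymethoxy)-6-methylbenzoic acid (racemic) | COCOc1c(OC)cc(C)c(C(=O)O)c1Oc1c(O)c(C)c(I)c2C(=O)OC(OC)c12 | intermediate
19 | depsidone iodide: seven-membered lactone between the a4 carbonyl and the b2 oxygen; a1 OCH3, a3 CH3, a6 OCH2OCH3, b3 CH3, b4 I, ring B fused to the 3-methoxy lactone (racemic) | COCOc1c(OC)cc(C)c2c1Oc1c(OC2=O)c(C)c(I)c3C(=O)OC(OC)c13 | intermediate
20 | as 19, with 4,4,5,5-tetramethyl-1,3,2-dioxaborolan-2-yl at b4 (racemic) | COCOc1c(OC)cc(C)c2c1Oc1c(OC2=O)c(C)c(B4OC(C)(C)C(C)(C)O4)c3C(=O)OC(OC)c13 | intermediate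
21 | as 19, with OH at b4 (racemic) | COCOc1c(OC)cc(C)c2c1Oc1c(OC2=O)c(C)c(O)c3C(=O)OC(OC)c13 | intermediate
22 | racemic lactol: depsidone with a1 OCH3, a3 CH3, a6 OH, b3 CH3, b4 OH and ring B fused to the 3-hydroxy lactone | COc1cc(C)c2c(c1O)Oc1c(c(C)c(O)c3c1C(O)OC3=O)OC2=O | intermediate
23 | (R)-lactol acetate: as 22, with the lactol hydroxyl acetylated, (R) at the acetal carbon | COc1cc(C)c2c(c1O)Oc1c(c(C)c(O)c3c1[C@H](OC(C)=O)OC3=O)OC2=O | intermediate
24 | CNP0211607.1: as 22, (R) at the lactol carbon | COc1cc(C)c2c(c1O)Oc1c(c(C)c(O)c3c1[C@H](O)OC3=O)OC2=O | target

## Step count and least certain steps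

Total step count: 16. Longest linear sequence: 14 steps (steps 1–4, 6, 7, 9–16); steps 5 and 8 make the two side components.

**Step 9 (key step).**
- What may go wrong: the electron-rich siloxyalkyne may be consumed by the Lewis-acidic cationic metal (oligomerisation, ketene-type decomposition) or insert in the reverse sense. The closure of a hexasubstituted ring from three internal alkynes is slow, so self-reaction of 12 or ionisation of its propargylic acyloxy acetal may take over.
- Fallback, from 12 back to 21: the oxygenated alkyne is given up and both ring B oxygens are brought in through silicon. Compound 12 and commercial trimethyl(prop-1-ynyl)silane under the same rhodium catalyst should give the bis(trimethylsilyl) cycloadduct F1. Its orientation is fixed because the two silyl groups avoid an ortho relationship. ICl (2.1 equiv) then gives the diiodide F2, and twofold borylation with N-oxide oxidation as in step 13 gives the resorcinol F3. Bu4NF cleaves the ester to the dihydroxy acid F4, and carbodiimide lactonisation, which can reach only the b2 hydroxyl, gives 21.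

**Step 7.**
- What may go wrong: ionisation of the acetal gives a cation that can also be captured at the alkyne terminus. HCl may add across the ynol ether, and the methoxymethyl ether may be attacked by the acyl chloride.
- Fallback, from 9 back to 12: 9 is treated with Et3SiOTf and 2,4,6-trimethylpyridine in CH2Cl2 at 0 °C. This converts the dimethyl acetal under basic buffering into the pyridinium salt F5 (not isolated), a tamed equivalent of the α-chloro ether with no free halide. Addition of 10 and i-Pr2NEt then gives 12.

**Step 10.**
- What may go wrong: electrophilic iodination of ring A at a2 (ortho to the methoxyl, para to the ether oxygen) may compete with ipso substitution at the carbonyl-flanked b4.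
- Fallback, from 16 back to 22: the halogen electrophile is replaced by a boron electrophile that does not attack aromatic C–H bonds. Bu4NF converts 16 into the silyl-bearing seco acid F6, and carbodiimide lactonisation gives the silyl depsidone F7. BCl3 (CH2Cl2, −78 to 0 °C) then effects ipso-borodesilylation at b4 with delivery from the neighbouring lactone carbonyl, and at the same time removes the methoxymethyl group and exchanges the acetal methoxyl. Aqueous work-up gives the boronic acid F8, and Me3NO gives 22.

**Step 6.**
- What may go wrong: the phenol of 5 is hydrogen-bonded to the ester and flanked on both sides, so C–O coupling may be slow. Twofold substitution or dehydrobromination of 7 could then dominate.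
- Fallback, from 5 back to 9: 5 is treated with trichloroethylene and K2CO3 in DMF to give the dichlorovinyl ether F9. n-BuLi (2.2 equiv, THF, −78 °C) gives the lithium aryloxyacetylide F10. Dimethoxycarbenium tetrafluoroborate adds the acetal carbon and gives 9.

**Step 15 (with step 16).**
- What may go wrong: enantiodiscrimination may be poor for a lactol whose carbon is flanked by the ortho aryloxy group, epimerisation may be slow relative to acyl transfer, and free 24 may epimerise again after release.
- Fallback, from 22 back to 24: 22 is peracetylated (Ac2O, pyridine) to the racemic triacetate F11. The enantiomers are separated by preparative chromatography on a chiral stationary phase to give the (R)-triacetate F12. All three acetates are then removed with an unselective esterase in pH 6 buffer at 5 °C, again by acyl–oxygen cleavage, to give 24.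

## Further compounds

F1 | step 9 | 2-(trimethylsilyl)ethyl 4-methoxy-2-{[3-methoxy-6-methyl-1-oxo-5,7-bis(trimethylsilyl)-1,3-dihydro-2-benzofuran-4-yl]oxy}-3-(methoxymethoxy)-6-methylbenzoate (racemic) | COCOc1c(OC)cc(C)c(C(=O)OCC[Si](C)(C)C)c1Oc1c([Si](C)(C)C)c(C)c([Si](C)(C)C)c2C(=O)OC(OC)c12
F2 | step 9 | 2-(trimethylsilyl)ethyl 2-[(5,7-diiodo-3-methoxy-6-methyl-1-oxo-1,3-dihydro-2-benzofuran-4-yl)oxy]-4-methoxy-3-(methoxymethoxy)-6-methylbenzoate (racemic) | COCOc1c(OC)cc(C)c(C(=O)OCC[Si](C)(C)C)c1Oc1c(I)c(C)c(I)c2C(=O)OC(OC)c12
F3 | step 9 | 2-(trimethylsilyl)ethyl 2-[(5,7-dihydroxy-3-methoxy-6-methyl-1-oxo-1,3-dihydro-2-benzofuran-4-yl)oxy]-4-methoxy-3-(methoxymethoxy)-6-methylbenzoate (racemic) | COCOc1c(OC)cc(C)c(C(=O)OCC[Si](C)(C)C)c1Oc1c(O)c(C)c(O)c2C(=O)OC(OC)c12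
F4 | step 9 | 2-[(5,7-dihydroxy-3-methoxy-6-methyl-1-oxo-1,3-dihydro-2-benzofuran-4-yl)oxy]-4-methoxy-3-(methoxymethoxy)-6-methylbenzoic acid (racemic) | COCOc1c(OC)cc(C)c(C(=O)O)c1Oc1c(O)c(C)c(O)c2C(=O)OC(OC)c12
F5 | step 7 | 1-[1-methoxy-3-(ring A aryloxy)prop-2-ynyl]-2,4,6-trimethylpyridinium trifluoromethanesulfonate (racemic) | COCOc1c(OC)cc(C)c(C(=O)OCC[Si](C)(C)C)c1OC#CC(OC)[n+]1c(C)cc(C)cc1C.[O-]S(=O)(=O)C(F)(F)F
F6 | step 10 | 2-{[5-hydroxy-3-methoxy-6-methyl-1-oxo-7-(trimethylsilyl)-1,3-dihydro-2-benzofuran-4-yl]oxy}-4-methoxy-3-(methoxymethoxy)-6-methylbenzoic acid (racemic) | COCOc1c(OC)cc(C)c(C(=O)O)c1Oc1c(O)c(C)c([Si](C)(C)C)c2C(=O)OC(OC)c12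
F7 | step 10 | depsidone as 19, with trimethylsilyl in place of iodine at b4 (racemic) | COCOc1c(OC)cc(C)c2c1Oc1c(OC2=O)c(C)c([Si](C)(C)C)c3C(=O)OC(OC)c13
F8 | step 10 | racemic lactol as 22, with B(OH)2 in place of the b4 hydroxyl | COc1cc(C)c2c(c1O)Oc1c(c(C)c(B(O)O)c3c1C(O)OC3=O)OC2=O
F9 | step 6 | 2-(trimethylsilyl)ethyl 2-{[(E)-1,2-dichloroethenyl]oxy}-4-methoxy-3-(methoxymethoxy)-6-methylbenzoate | COCOc1c(OC)cc(C)c(C(=O)OCC[Si](C)(C)C)c1O/C(Cl)=C\Cl
F10 | step 6 | lithium acetylide of the ring A aryl ethynyl ether | COCOc1c(OC)cc(C)c(C(=O)OCC[Si](C)(C)C)c1OC#C[Li]
F11 | step 15 | racemic triacetate of 22 (acetates at the a6 oxygen, the b4 oxygen and the lactol oxygen) | COc1cc(C)c2c(c1OC(C)=O)Oc1c(c(C)c(OC(C)=O)c3c1C(OC(C)=O)OC3=O)OC2=O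
F12 | step 15 | (R)-triacetate of 24 | COc1cc(C)c2c(c1OC(C)=O)Oc1c(c(C)c(OC(C)=O)c3c1[C@H](OC(C)=O)OC3=O)OC2=O
A1 | alternative 1 | 3-benzyloxy-4-(3,3-diethoxyprop-1-en-2-yl)-4-(methoxymethoxy)-2-methylcyclobut-2-en-1-one | C=C(C(OCC)OCC)C1(OCOC)C(OCc2ccccc2)=C(C)C1=O
A2 | alternative 1 | 3-benzyloxy-5-(diethoxymethyl)-4-(methoxymethoxy)-2-methylphenol | Cc1c(O)cc(C(OCC)OCC)c(OCOC)c1OCc1ccccc1
A3 | alternative 2 | spiro ketal of 8-benzyloxy-7-methoxy-5-methyl-4H-1,3-benzodioxin-4-one (spiro at C2) with a 4-oxocyclohexa-2,5-diene carrying 2-formyl, 3-methoxycarbonyl and 5-methyl | COc1cc(C)c2c(c1OCc1ccccc1)OC1(OC2=O)C=C(C)C(=O)C(C(=O)OC)=C1C=O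
A4 | alternative 2 | O-benzyl depsidone with formyl at b6, methoxycarbonyl at b5 and free hydroxyl at b4 | COc1cc(C)c2c(c1OCc1ccccc1)Oc1c(c(C)c(O)c(C(=O)OC)c1C=O)OC2=O
A5 | alternative 3 | tert-butyl 2-formyl-3-hydroxy-4-[(5-hydroxy-4-methoxy-2-methylbenzoyl)oxy]-6-(methoxymethoxy)-5-methylbenzoate | COc1cc(C)c(C(=O)Oc2c(O)c(C=O)c(C(=O)OC(C)(C)C)c(OCOC)c2C)cc1O
A6 | alternative 3 | depsidone with free a6 hydroxyl, formyl at b6, tert-butoxycarbonyl at b5 and methoxymethoxy at b4 | COc1cc(C)c2c(c1O)Oc1c(c(C)c(OCOC)c(C(=O)OC(C)(C)C)c1C=O)OC2=O
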